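**Plan**

- Numbering and faces: C1 quaternary methyl carbon (ring fusion), C2/C3 CH2, C4 isopropyl carbinol, C5 fusion CH, C6 benzoyloxy carbon, C7 CH2, C8(Me)=C9, C10 angeloyloxy carbon; ring A = C1–C5, ring B = C1, C5–C10; β = face of the C1 methyl, α = the other face.
- Cuts: C10–O (angelate, made with inversion), O6–benzoyl, C8–CH3, C4–isopropyl, and last the ring-fusion bond C1–C5.
- Enabling feature: C1–C5 ties the quaternary C1 to a CH flanked by the oxygenated C6. With C1 on C6 instead, the skeleton is a decalin (rings C1–C6 and C1/C6–C10), so one 1,2-shift of C1 from C6 to C5 shrinks the first cyclohexane to ring A and enlarges the second to ring B, leaving C6 as a ketone.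
- Forward: (S)-Wieland–Miescher ketone → all-cis 4,5,6-trioxygenated cis-decalin with a C5 mesylate → hydroazulenone (both rings resized in one step) → C6 benzoate → C4 isopropyl carbinol → ring-B enone, C8 methyl, C10 angelate.
- Stereochemistry: C1 from the purchased ketone; C5 by inversion at the mesylate carbon (β-oxygens from an OH-directed osmylation); C6 by thermodynamic dissolving-metal reduction; C4 by addition anti to the angular methyl; C10 by hydride attack anti to the methyl, then Mitsunobu inversion; Z-olefin from angelic acid.

Key step: step 7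

Assumption: (S)-(+)-Wieland–Miescher ketone is bought as the single enantiomer, and the C8 methyl is added only after the rearrangement, because a ring methyl carried through the decalin stage would be an uncontrolled stereocentre that decides which chair–chair form of the rearrangement substrate is populated.

**Route**

Step 1
Reactants: 1 (S)-(+)-Wieland–Miescher ketone
Product: 2 hydroxy enone (C4 ketone, C5=C6, 10β-OH)
Conditions: NaBH4 (0.3 equiv), EtOH, −10 °C
Reagents that add atoms: none
Why: Chemoselective borohydride reduction of the saturated ketone beside the less electrophilic enone; hydride adds axially, anti to the angular methyl, so the C10 hydroxyl is equatorial and β (cis to the methyl), a temporary stereocentre used later as a conformational anchor.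

Step 2
Reactants: 2 hydroxy enone
Product: 3 10β-triisopropylsilyl (TIPS) ether of 2
Conditions: TIPSOTf, 2,6-lutidine, CH2Cl2, −78 → 0 °C
Reagents that add atoms: triisopropylsilyl triflate, CC(C)[Si](C(C)C)(C(C)C)OS(=O)(=O)C(F)(F)F
Why: Silyl triflate silylation of a hindered secondary alcohol; C10 is carried as this β-silyl ether rather than as a ketal because a single β-substituent is equatorial in exactly the chair–chair form of 8 that has the mesylate equatorial, and TIPS outlasts the later removal of TBS.

Step 3
Reactants: 3 silyl ether enone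
Product: 4 allylic alcohol (4β-OH, C5=C6, 10β-OTIPS)
Conditions: NaBH4, CeCl3·7H2O, MeOH, −78 → −20 °C
Reagents that add atoms: none
Why: Luche 1,2-reduction of the enone; hydride enters from the α face, as in related 10-methyl-octalones and steroidal 4-en-3-ones, giving the pseudo-equatorial 4β-alcohol that will direct the osmylation.

Step 4
Reactants: 4 allylic alcohol
Product: 6 all-cis 4β/5β/6β-triol of the cis-decalin (10β-OTIPS), via osmate ester TMEDA chelate 5 (not isolated)
Conditions: OsO4 (1.0 equiv), TMEDA (1.1 equiv), CH2Cl2, −78 °C; then aq. Na2SO3, THF, 60 °C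
Reagents that add atoms: osmium tetroxide, O=[Os](=O)(=O)=O; TMEDA, CN(C)CCN(C)C (held only in 5)
Why: Hydroxyl-directed dihydroxylation: the OsO4–TMEDA complex is hydrogen-bonded by the allylic C4 hydroxyl and adds to the same β face of C5=C6 against the steric bias of the angular methyl, so O4, O5, O6 and the C1 methyl are all cis (cis-decalin); sulfite then cleaves the osmate ester.

Step 5
Reactants: 6 all-cis triol
Product: 7 4β-tert-butyldimethylsilyl (TBS) ether 5β,6β-diol
Conditions: TBSCl (1.1 equiv), imidazole, DMF, 0 °C
Reagents that add atoms: tert-butyldimethylsilyl chloride, CC(C)(C)[Si](C)(C)Cl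
Why: Regioselective silylation of the less hindered secondary alcohol: the C5 hydroxyl is flanked by the fully substituted C6 and by C4, and the C6 hydroxyl is tertiary, so the bulky chlorosilane should take O4.

Step 6
Reactants: 7 silyl ether diol
Product: 8 hydroxy mesylate (4β-OTBS, 5β-OMs, angular 6β-OH, 10β-OTIPS, cis-decalin)
Conditions: MsCl, Et3N, CH2Cl2, −20 → 0 °C
Reagents that add atoms: methanesulfonyl chloride, CS(=O)(=O)Cl
Why: Sulfonylation of the remaining secondary alcohol through sulfene, which tolerates the hindered site; the tertiary angular hydroxyl does not react and, being cis to the mesylate, cannot close an epoxide.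

Step 7
Reactants: 8 hydroxy mesylate
Product: 9 trans-fused hydroazulen-6-one (1β-Me, 5α-H, 4β-OTBS, 10β-OTIPS)
Conditions: KOtBu (1.1 equiv), tBuOH/THF (1:4), 0 °C → rt
Reagents that add atoms: none
Why: KOtBu deprotonates the angular C6 hydroxyl and the alkoxide drives a concerted 1,2-shift of the C6–C1 bond onto C5 with loss of mesylate, the C6 oxygen becoming the ketone (semipinacol rearrangement; the closest known reaction type is the base-induced rearrangement of angular-hydroxy decalin sulfonates to hydroazulenones). Ring A (C1–C5) closes by contraction of the mesylate-bearing cyclohexane as C1 bonds to C5, and ring B (C1, C5–C10) by one-carbon expansion of the other cyclohexane as C5 is inserted between C1 and C6. C5 is the only new stereocentre: C1 arrives anti to the departing β-mesylate, so C5 is inverted and its hydrogen ends α, trans to the C1 methyl, while C1 migrates with retention. The step needs C6–C1 rather than C6–C7 to migrate, which demands an equatorial mesylate; the substrate secures this because the other chair–chair form would put the mesylate syn-diaxial to the C1 methyl and the C10 silyloxy group syn-diaxial to the C6 oxygen. The cis relation of O5 and O6 excludes epoxide formation, the silylated O4 cannot push its own antiperiplanar bond (C4–C3), and the base is consumed as the reaction proceeds, so the β-silyloxy ketone is not left in excess alkoxide.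

Step 8
Reactants: 9 hydroazulen-6-one
Product: 10 6α-alcohol
Conditions: Li, NH3(l)/THF, EtOH (2 equiv), −78 °C
Reagents that add atoms: none
Why: Dissolving-metal reduction of the ketone under thermodynamic control should give the more stable equatorial 6α-alcohol (trans to the C1 methyl, cis to H5), whereas a hydride reagent would attack the open α face and give the axial 6β-epimer, the same contrast as for hindered steroidal ketones such as 11-ketones.

Step 9
Reactants: 10 6α-alcohol; 11 benzoyl chloride
Product: 12 6α-benzoate
Conditions: BzCl, pyridine, DMAP (cat.), CH2Cl2, 0 °C → rt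
Reagents that add atoms: benzoyl chloride, O=C(Cl)c1ccccc1
Why: DMAP-catalysed acylation of the unhindered equatorial secondary alcohol with an acid chloride.

Step 10
Reactants: 12 6α-benzoate
Product: 13 4β-alcohol (6α-OBz, 10β-OTIPS)
Conditions: HF·pyridine, pyridine, THF, 0 °C → rt
Reagents that add atoms: none
Why: Acidic fluoride desilylation, in which a secondary TBS ether is lost much faster than the hindered TIPS ether; the benzoate is untouched and, being 1,3-anti to O4, should not migrate.

Step 11
Reactants: 13 4β-alcohol
Product: 14 C4 ketone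
Conditions: Dess–Martin periodinane, CH2Cl2, 0 °C → rt
Reagents that add atoms: none
Why: Dess–Martin oxidation of the secondary alcohol under near-neutral conditions, so the β-benzoyloxy ketone is not exposed to base (no E1cB loss of benzoate).

Step 12
Reactants: 14 C4 ketone; 15 isopropylmagnesium chloride
Product: 16 tertiary alcohol (4β-OH, 4α-isopropyl)
Conditions: CeCl3 (anhydrous), iPrMgCl, THF, −78 °C; then H2O
Reagents that add atoms: isopropylmagnesium chloride, CC(C)[Mg]Cl
Why: Organocerium 1,2-addition: the weakly basic, strongly nucleophilic isopropylcerium reagent adds to the cyclopentanone faster than to the benzoate and without enolisation, and because the β face of C4=O is screened by the 1,3-related angular methyl the isopropyl group enters from the α face and the hydroxyl ends β.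

Step 13
Reactants: 16 tertiary alcohol
Product: 17 4β,10β-diol (6α-OBz)
Conditions: TBAF, AcOH, THF, 45 °C
Reagents that add atoms: none
Why: Fluoride cleavage of the TIPS ether, buffered with acetic acid to protect the benzoate.

Step 14
Reactants: 17 diol
Product: 18 C10 ketone
Conditions: Dess–Martin periodinane, CH2Cl2, rt
Reagents that add atoms: none
Why: Dess–Martin oxidation of the only secondary alcohol; the tertiary C4 hydroxyl is inert, and the C10 stereocentre, its anchoring role over, is erased.

Step 15
Reactants: 18 C10 ketone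
Product: 20 cyclohept-8-en-10-one with 4-OTMS, via bis-trimethylsilyl derivative 19 (not isolated)
Conditions: TMSOTf, Et3N, CH2Cl2, 0 °C; then Pd(OAc)2 (1.1 equiv), MeCN, rt
Reagents that add atoms: trimethylsilyl triflate, C[Si](C)(C)OS(=O)(=O)C(F)(F)F
Why: Saegusa–Ito dehydrogenation: soft enolisation can only occur toward C9 because C1 is quaternary (the tertiary hydroxyl is silylated in passing, which protects it for the next step), and Pd(OAc)2 converts the enol silyl ether into the C8=C9 enone by β-hydride elimination.

Step 16
Reactants: 20 enone; 21 methyllithium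
Product: 24 8-methyl-8-en-10-one with free 4β-OH, via enol silyl ether 22 (not isolated), via enone silyl ether 23 (not isolated)
Conditions: MeLi, CuI (Me2CuLi), TMSCl, THF, −78 °C; then Pd(OAc)2 (1.1 equiv), MeCN, rt; then 1 M HCl, THF, 0 °C
Reagents that add atoms: methyllithium, [Li]C (used as Me2CuLi); chlorotrimethylsilane, C[Si](C)(C)Cl (silicon only in 22)
Why: Cuprate conjugate addition with TMSCl trapping places the methyl at C8 and gives the enol silyl ether regiospecifically, a second Saegusa–Ito oxidation restores the C8=C9 double bond (erasing the C8 stereocentre formed in passing), and dilute acid frees the tertiary alcohol from its TMS ether.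

Step 17
Reactants: 24 β-methyl enone
Product: 25 10β-allylic alcohol
Conditions: NaBH4, CeCl3·7H2O, MeOH, −40 °C
Reagents that add atoms: none
Why: Luche 1,2-reduction; hydride should add anti to the pseudo-axial C1 methyl, as in reductions of ketones next to a methyl-bearing trans ring fusion, giving the pseudo-equatorial 10β-alcohol (cis to the methyl), deliberately the epimer opposite to the target.

Step 18
Reactants: 25 10β-allylic alcohol; 26 angelic acid
Product: 27 target compound
Conditions: angelic acid, PPh3, DIAD, toluene, 0 °C → rt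
Reagents that add atoms: angelic acid, C/C=C(/C)C(=O)O
Why: Mitsunobu esterification: SN2 displacement of the activated allylic oxygen by the carboxylate inverts C10 to the α (axial) ester of the target, the nucleophile approaching anti to the C1 methyl; no acyl-activated angelate is formed, so the Z olefin should not isomerise, and the tertiary C4 hydroxyl is inert to the reagents.

**Compound list**

1 | (S)-(+)-Wieland–Miescher ketone, (8aS)-8a-methyl-3,4,8,8a-tetrahydronaphthalene-1,6(2H,7H)-dione | C[C@]12CCC(=O)C=C1CCCC2=O | starting material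
2 | hydroxy enone: C4 ketone, C5=C6, 10β-OH cis to the 1β-methyl, (4aS,5S)-5-hydroxy-4a-methyl-4,4a,5,6,7,8-hexahydronaphthalen-2(3H)-one | C[C@]12CCC(=O)C=C1CCC[C@@H]2O | intermediate
3 | 10β-TIPS ether of 2 | C[C@]12CCC(=O)C=C1CCC[C@@H]2O[Si](C(C)C)(C(C)C)C(C)C | intermediate
4 | allylic alcohol: 4β-OH, C5=C6, 10β-OTIPS | C[C@]12CC[C@H](O)C=C1CCC[C@@H]2O[Si](C(C)C)(C(C)C)C(C)C | intermediate
5 | osmate ester–TMEDA chelate: cyclic OsO2 diester on O5β and O6β, 4β-OH, 10β-OTIPS | C[C@]12CC[C@H](O)[C@@H]3O[Os](=O)(=O)O[C@]13CCC[C@@H]2O[Si](C(C)C)(C(C)C)C(C)C.CN(C)CCN(C)C | intermediate (not isolated)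
6 | all-cis triol: 4β,5β,6β-OH, cis-decalin, 10β-OTIPS | C[C@]12CC[C@H](O)[C@H](O)[C@@]1(O)CCC[C@@H]2O[Si](C(C)C)(C(C)C)C(C)C | intermediate
7 | 4β-OTBS 5β,6β-diol, 10β-OTIPS | C[C@]12CC[C@H](O[Si](C)(C)C(C)(C)C)[C@H](O)[C@@]1(O)CCC[C@@H]2O[Si](C(C)C)(C(C)C)C(C)C | intermediate
8 | hydroxy mesylate: 4β-OTBS, 5β-OMs, angular 6β-OH, 10β-OTIPS, cis-decalin | C[C@]12CC[C@H](O[Si](C)(C)C(C)(C)C)[C@H](OS(C)(=O)=O)[C@@]1(O)CCC[C@@H]2O[Si](C(C)C)(C(C)C)C(C)C | intermediate
9 | trans-fused hydroazulen-6-one: 1β-Me, 5α-H, 4β-OTBS, 10β-OTIPS | O=C1CCC[C@H](O[Si](C(C)C)(C(C)C)C(C)C)[C@@]2(C)CC[C@H](O[Si](C)(C)C(C)(C)C)[C@H]12 | intermediate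
10 | 6α-alcohol: 4β-OTBS, 10β-OTIPS | O[C@H]1CCC[C@H](O[Si](C(C)C)(C(C)C)C(C)C)[C@@]2(C)CC[C@H](O[Si](C)(C)C(C)(C)C)[C@H]12 | intermediate
11 | benzoyl chloride | O=C(Cl)c1ccccc1 | starting material
12 | 6α-benzoate: 4β-OTBS, 10β-OTIPS | O=C(c1ccccc1)O[C@H]2CCC[C@H](O[Si](C(C)C)(C(C)C)C(C)C)[C@@]3(C)CC[C@H](O[Si](C)(C)C(C)(C)C)[C@H]23 | intermediate
13 | 4β-alcohol: 6α-OBz, 10β-OTIPS | O=C(c1ccccc1)O[C@H]2CCC[C@H](O[Si](C(C)C)(C(C)C)C(C)C)[C@@]3(C)CC[C@H](O)[C@H]23 | intermediate
14 | C4 ketone: 6α-OBz, 10β-OTIPS | O=C(c1ccccc1)O[C@H]2CCC[C@H](O[Si](C(C)C)(C(C)C)C(C)C)[C@@]3(C)CCC(=O)[C@H]23 | intermediate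
15 | isopropylmagnesium chloride | CC(C)[Mg]Cl | starting material
16 | tertiary alcohol: 4β-OH, 4α-isopropyl, 6α-OBz, 10β-OTIPS | O=C(c1ccccc1)O[C@H]2CCC[C@H](O[Si](C(C)C)(C(C)C)C(C)C)[C@@]3(C)CC[C@@](O)(C(C)C)[C@H]23 | intermediate
17 | 4β,10β-diol: 4α-isopropyl, 6α-OBz | O=C(c1ccccc1)O[C@H]2CCC[C@H](O)[C@@]3(C)CC[C@@](O)(C(C)C)[C@H]23 | intermediate
18 | C10 ketone: 4β-OH, 4α-isopropyl, 6α-OBz | O=C(c1ccccc1)O[C@H]2CCCC(=O)[C@@]3(C)CC[C@@](O)(C(C)C)[C@H]23 | intermediate
19 | bis-TMS derivative: C9=C10 enol silyl ether, 4β-OTMS | O=C(c1ccccc1)O[C@H]2CCC=C(O[Si](C)(C)C)[C@@]3(C)CC[C@@](O[Si](C)(C)C)(C(C)C)[C@H]23 | intermediate (not isolated)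
20 | cyclohept-8-en-10-one: C8=C9, C10 ketone, 4β-OTMS, 6α-OBz | O=C(c1ccccc1)O[C@H]2CC=CC(=O)[C@@]3(C)CC[C@@](O[Si](C)(C)C)(C(C)C)[C@H]23 | intermediate
21 | methyllithium | [Li]C | starting material
22 | enol silyl ether: C8 methyl (configuration not defined, centre erased in the same flask), C9=C10–OTMS, 4β-OTMS | O=C(c1ccccc1)O[C@H]2CC(C)C=C(O[Si](C)(C)C)[C@@]3(C)CC[C@@](O[Si](C)(C)C)(C(C)C)[C@H]23 | intermediate (not isolated)
23 | 8-methyl-8-en-10-one, 4β-OTMS | O=C(c1ccccc1)O[C@H]2CC(C)=CC(=O)[C@@]3(C)CC[C@@](O[Si](C)(C)C)(C(C)C)[C@H]23 | intermediate (not isolated)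
24 | 8-methyl-8-en-10-one: 4β-OH, 4α-isopropyl, 6α-OBz | O=C(c1ccccc1)O[C@H]2CC(C)=CC(=O)[C@@]3(C)CC[C@@](O)(C(C)C)[C@H]23 | intermediate
25 | 10β-allylic alcohol: C8(Me)=C9, 4β-OH, 6α-OBz | O=C(c1ccccc1)O[C@H]2CC(C)=C[C@H](O)[C@@]3(C)CC[C@@](O)(C(C)C)[C@H]23 | intermediate
26 | angelic acid, (Z)-2-methylbut-2-enoic acid | C/C=C(/C)C(=O)O | starting material
27 | target: 10α-angeloyloxy-6α-benzoyloxy-4β-hydroxy-4α-isopropyl-1β,8-dimethyl trans-hydroazul-8-ene | C/C=C(/C)C(=O)O[C@@H]1C=C(C)C[C@H](OC(=O)c2ccccc2)[C@@H]2[C@]1(C)CC[C@@]2(O)C(C)C | target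

**Step count and risks**

Total steps: 18. Longest linear sequence: 18 steps (1 → 27).

Steps most likely to fail:

1. Step 7 (key rearrangement). What may go wrong: migration of the other angular bond (C6–C7) through the minor chair–chair form, base-induced E2 loss of the mesylate, 1,3-transfer of the TBS group to the C6 alkoxide, or enolisation of the β-silyloxy ketone product with epimerisation at C5 or loss of silanolate. The fallback sets out from mesylate 8 and comes back at ketone 9. The shift is triggered by electrophilic pull instead of alkoxide push: Et3Al in CH2Cl2 at −78 → 0 °C turns the hydroxyl into an aluminium alkoxide that at the same time activates the neighbouring sulfonate (organoaluminium-promoted pinacol-type rearrangement of β-mesyloxy alcohols). No Brønsted base is present, so elimination, silyl transfer and enolate chemistry are shut off. This path passes through no new compound (F0).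

2. Step 18 (Mitsunobu angeloylation). What may go wrong: slow SN2 at a secondary allylic carbon next to the quaternary C1, leakage through an allyl cation with loss of stereochemical integrity or allylic transposition; the step also relies on α-selective hydride delivery in step 17. The fallback sets out from enone 24 and comes back at 27. A reagent-controlled CBS reduction with (S)-2-methyl-CBS-oxazaborolidine and catecholborane (toluene, −60 °C), in which the quaternary C1 side acts as the large group, should deliver hydride to the β face and give the 10α-allylic alcohol F1. This is esterified with retention by the mixed anhydride of angelic acid 26 and 2,4,6-trichlorobenzoyl chloride (Et3N, then the alcohol, toluene, 75 °C), a known way to angelates without Z→E isomerisation.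

3. Step 5 (regioselective silylation). What may go wrong: poor discrimination between the two secondary hydroxyls, giving silylation at O5 or bis-silylation. The fallback sets out from triol 6 and comes back at ketone 9. The order is reversed and the sulfonate is placed first by tin direction: the dibutylstannylene acetal (Bu2SnO, toluene, reflux) activates the equatorial oxygen of a cis-vicinal pair, here O5, and TsCl/Et3N (CH2Cl2, 0 °C) should give the C5 tosylate diol F2. The only remaining secondary hydroxyl (C4) is then silylated (TBSOTf, 2,6-lutidine, −78 °C) to the 4β-OTBS tosylate F3, whose potassium alkoxide (KOtBu, tBuOH/THF) undergoes the same 1,2-shift to 9.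

**Further compounds**

F0 | step 7 | none | none
F1 | step 18 | 10α-allylic alcohol (C8(Me)=C9, 4β-OH, 4α-isopropyl, 6α-OBz) | O=C(c1ccccc1)O[C@H]2CC(C)=C[C@@H](O)[C@@]3(C)CC[C@@](O)(C(C)C)[C@H]23
F2 | step 5 | C5 β-tosylate with free 4β-OH and angular 6β-OH, 10β-OTIPS | C[C@]12CC[C@H](O)[C@H](OS(=O)(=O)c3ccc(C)cc3)[C@@]1(O)CCC[C@@H]2O[Si](C(C)C)(C(C)C)C(C)C
F3 | step 5 | 4β-OTBS C5 β-tosylate, angular 6β-OH, 10β-OTIPS | C[C@]12CC[C@H](O[Si](C)(C)C(C)(C)C)[C@H](OS(=O)(=O)c3ccc(C)cc3)[C@@]1(O)CCC[C@@H]2O[Si](C(C)C)(C(C)C)C(C)C
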